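**Retrosynthetic overview** (locants count from the CHBr terminus, C1, to CH2Cl, C8)
1. The oxirane is the only ring; it is closed last by hydroxyl-directed, intramolecular oxygen delivery from C6–OH to the 3E-alkene of an acyclic dienyl bromohydrin.
2. C4–C5 disconnection: a (1E,3Z)-dienylmagnesium (C1–C4) opens a chiral cyclic sulfate (C5–C8), so the base-labile bromohydrin is only unveiled by acid.
3. The cyclic sulfate comes from a bromodiol, made by invertive bromide opening of the Sharpless epoxy alcohol of (E)-4-chloro-3-methylbut-2-en-1-ol (sets C6 and C7; Cl is installed before Br), itself from prenyl acetate.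
4. The dienyl iodide comes from anti-hydrochlorination of a 1-bromoalkyne (Z-bromochloroalkene), after Zr-catalysed syn-carboalumination/iodination of TMS-butadiyne (E-alkene), from TMS-acetylene.
5. Ring order: the cyclic sulfate is a transient ring, opened at the fragment union; the oxirane is formed in the final step.

Assumption: only substrates, intermediates and products are numbered; reagents, catalysts and solvents are named where used, and a one-pot sequence counts as one step.

**Branch A (C5–C8)**

Step 1
Reactants: 1 3-methylbut-2-en-1-yl acetate (prenyl acetate)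
Product: 2 (2E)-4-hydroxy-3-methylbut-2-en-1-yl acetate
Conditions: SeO2 (cat.), t-BuOOH (70% aq.), salicylic acid (cat.), CH2Cl2, rt
Reagents that add atoms: tert-butyl hydroperoxide CC(C)(C)OO
Why: Sharpless–Umbreit SeO2/t-BuOOH allylic oxidation (ene reaction then [2,3]-shift) hydroxylates only the E-methyl group of the trisubstituted alkene and leaves the acetate intact.

Step 2
Reactants: 2 (2E)-4-hydroxy-3-methylbut-2-en-1-yl acetate
Product: 3 (2E)-4-chloro-3-methylbut-2-en-1-yl acetate
Conditions: PPh3, NCS, THF, 0 °C to rt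
Reagents that add atoms: N-chlorosuccinimide O=C1CCC(=O)N1Cl
Why: Appel-type deoxychlorination displaces the primary allylic oxyphosphonium by SN2 without allylic transposition or loss of E geometry, so chlorine is in place before any bromine is introduced.

Step 3
Reactants: 3 (2E)-4-chloro-3-methylbut-2-en-1-yl acetate
Product: 4 (2E)-4-chloro-3-methylbut-2-en-1-ol
Conditions: HCl (cat., from AcCl), MeOH, 0 °C to rt
Reagents that add atoms: none
Why: Acid-catalysed transesterification removes the acetate without touching the primary allylic chloride, which basic methanolysis could displace.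

Step 4
Reactants: 4 (2E)-4-chloro-3-methylbut-2-en-1-ol
Product: 5 [(2R,3S)-3-(chloromethyl)-3-methyloxiran-2-yl]methanol
Conditions: Ti(OiPr)4 (10 mol%), D-(−)-diethyl tartrate (12 mol%), t-BuOOH (in isooctane), 4 Å MS, CH2Cl2, −20 °C
Reagents that add atoms: tert-butyl hydroperoxide CC(C)(C)OO
Why: Katsuki–Sharpless asymmetric epoxidation of this geraniol-type allylic alcohol with the D-(−)-tartrate catalyst delivers oxygen to the face that gives the (2R,3S)-epoxy alcohol, fixing the future carbinol carbon and the future bromide-bearing carbon.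

Step 5
Reactants: 5 [(2R,3S)-3-(chloromethyl)-3-methyloxiran-2-yl]methanol
Product: 6 (2R,3R)-3-bromo-4-chloro-3-methylbutane-1,2-diol
Conditions: Ti(OiPr)4 (1.5 equiv), Et2NH·HBr (2 equiv), CH2Cl2, rt; aqueous work-up
Reagents that add atoms: diethylammonium bromide CC[NH2+]CC.[Br-]
Why: Titanium-mediated regioselective opening of a 2,3-epoxy alcohol by bromide occurs at C3 (favoured by the Ti chelate and because C3 is the tertiary carbon) with SN2-type inversion, giving the (R)-tertiary bromide while C2 keeps its oxygen and configuration.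

Step 6
Reactants: 6 (2R,3R)-3-bromo-4-chloro-3-methylbutane-1,2-diol
Product: 8 (4R)-4-[(2R)-2-bromo-1-chloropropan-2-yl]-1,3,2-dioxathiolane 2,2-dioxide, via cyclic sulfite 7 (not isolated)
Conditions: SOCl2, CCl4, reflux; then 0 °C, MeCN/H2O, RuCl3·3H2O (0.5 mol%), NaIO4, rt
Reagents that add atoms: thionyl chloride O=S(Cl)Cl; sodium periodate [Na+].[O-]I(=O)(=O)=O
Why: The Sharpless one-pot cyclic sulfate synthesis (cyclic sulfite, then RuO4-catalysed oxidation) activates the diol as an epoxide equivalent under acidic to neutral conditions, so the bromohydrin never meets base and no stereocentre is touched.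

**Branch B (C1–C4)**

Step 7
Reactants: 9 ethynyl(trimethyl)silane (2 equiv)
Product: 10 1,4-bis(trimethylsilyl)buta-1,3-diyne
Conditions: CuCl (5 mol%), TMEDA (cat.), O2, acetone, rt
Reagents that add atoms: none
Why: Glaser–Hay oxidative homocoupling of the terminal alkyne gives the symmetrical diyne.

Step 8
Reactants: 10 1,4-bis(trimethylsilyl)buta-1,3-diyne
Product: 12 buta-1,3-diyn-1-yl(trimethyl)silane, via lithium diynide 11 (not isolated)
Conditions: MeLi·LiBr (1.05 equiv), Et2O, rt; sat. aq. NH4Cl (product used as a solution)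
Reagents that add atoms: none
Why: Selective mono-protodesilylation: one equivalent of MeLi attacks silicon and expels the lithium diynide, which as an anion resists a second desilylation and is protonated on work-up.

Step 9
Reactants: 12 buta-1,3-diyn-1-yl(trimethyl)silane
Product: 14 [(3E)-4-iodo-3-methylbut-3-en-1-yn-1-yl](trimethyl)silane, via alkenylalane 13 (not isolated)
Conditions: Me3Al (2.5 equiv), Cp2ZrCl2 (25 mol%), CH2Cl2, rt; then I2, THF, −30 to 0 °C
Reagents that add atoms: trimethylaluminium C[Al](C)C; iodine II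
Why: Negishi Zr-catalysed carboalumination adds Me–Al syn across the terminal alkyne with methyl on the internal carbon (the silylalkyne is inert), and iodinolysis with retention gives the (E)-trisubstituted alkenyl iodide.

Step 10
Reactants: 14 [(3E)-4-iodo-3-methylbut-3-en-1-yn-1-yl](trimethyl)silane
Product: 15 (1E)-4-bromo-1-iodo-2-methylbut-1-en-3-yne
Conditions: NBS (1.2 equiv), AgNO3 (10 mol%), acetone, rt, dark
Reagents that add atoms: N-bromosuccinimide O=C1CCC(=O)N1Br
Why: Silver-catalysed desilylative bromination (silver acetylide from the silylalkyne, then electrophilic bromination by NBS) gives the 1-bromoalkyne directly and leaves the alkenyl iodide untouched.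

Step 11
Reactants: 15 (1E)-4-bromo-1-iodo-2-methylbut-1-en-3-yne
Product: 16 (1E,3Z)-4-bromo-3-chloro-1-iodo-2-methylbuta-1,3-diene
Conditions: LiCl (3 equiv), Pd(OAc)2 (5 mol%), AcOH, rt
Reagents that add atoms: lithium chloride [Li+].[Cl-]
Why: Pd(II)-catalysed anti-hydrochlorination of the 1-bromoalkyne (trans-chloropalladation with chloride entering at the carbon remote from bromine, then protodepalladation) places H and Cl trans, hence Cl and Br cis, giving the (Z)-bromochloroalkene while Pd stays Pd(II) and does not engage the C–I bond.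

**Union and ring closure**

Step 12
Reactants: 16 (1E,3Z)-4-bromo-3-chloro-1-iodo-2-methylbuta-1,3-diene; 8 (4R)-4-[(2R)-2-bromo-1-chloropropan-2-yl]-1,3,2-dioxathiolane 2,2-dioxide
Product: 19 (2R,3R,5E,7Z)-2,8-dibromo-1,7-dichloro-2,6-dimethylocta-5,7-dien-3-ol, via dienylmagnesium chloride 17 (not isolated), via magnesium alkyl sulfate 18 (not isolated)
Conditions: 16 (1.2 equiv), i-PrMgCl·LiCl (1.15 equiv), THF, −40 °C; CuI (10 mol%), then 8, −40 to −20 °C; then 20% aq. H2SO4, Et2O, rt
Reagents that add atoms: none
Why: Chemoselective iodine–magnesium exchange (C–I reacts far faster than C–Br or C–Cl) followed by copper-catalysed SN2 opening of the cyclic sulfate at its primary carbon joins the fragments with retention of the E geometry, and acid hydrolysis of the sulfate monoester (S–O cleavage) releases the secondary alcohol with both stereocentres unchanged.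

Step 13
Reactants: 19 (2R,3R,5E,7Z)-2,8-dibromo-1,7-dichloro-2,6-dimethylocta-5,7-dien-3-ol
Product: 20 (2R,3R)-3-bromo-1-[(2S,3R)-3-[(Z)-2-bromo-1-chloroethenyl]-3-methyloxiran-2-yl]-4-chloro-3-methylbutan-2-ol
Conditions: VO(acac)2 (5 mol%), t-BuOOH (1.5 equiv, in decane), CH2Cl2, 0 °C to rt
Reagents that add atoms: tert-butyl hydroperoxide CC(C)(C)OO
Why: Vanadium-catalysed hydroxyl-directed (Mihelich-type) epoxidation of the homoallylic alcohol transfers oxygen intramolecularly within the vanadate ester through a chair-like transition state (bulky carbinol substituent equatorial, alkene arm placed to avoid A1,3 strain with the cis methyl), giving the 1,3-syn epoxy alcohol, i.e. (2S,3R) at the oxirane, while the electron-poor bromochloroalkene is not epoxidised.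

**Compound list**
1 | 3-methylbut-2-en-1-yl acetate (prenyl acetate) | CC(C)=CCOC(C)=O | starting material
2 | (2E)-4-hydroxy-3-methylbut-2-en-1-yl acetate | OC/C(C)=C/COC(C)=O | intermediate
3 | (2E)-4-chloro-3-methylbut-2-en-1-yl acetate | ClC/C(C)=C/COC(C)=O | intermediate
4 | (2E)-4-chloro-3-methylbut-2-en-1-ol | ClC/C(C)=C/CO | intermediate
5 | [(2R,3S)-3-(chloromethyl)-3-methyloxiran-2-yl]methanol | OC[C@H]1O[C@]1(C)CCl | intermediate
6 | (2R,3R)-3-bromo-4-chloro-3-methylbutane-1,2-diol | C[C@](Br)(CCl)[C@H](O)CO | intermediate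
7 | (4R)-4-[(2R)-2-bromo-1-chloropropan-2-yl]-1,3,2-dioxathiolane 2-oxide (both S-epimers) | C[C@](Br)(CCl)[C@H]1COS(=O)O1 | intermediate
8 | (4R)-4-[(2R)-2-bromo-1-chloropropan-2-yl]-1,3,2-dioxathiolane 2,2-dioxide | C[C@](Br)(CCl)[C@H]1COS(=O)(=O)O1 | intermediate
9 | ethynyl(trimethyl)silane | C#C[Si](C)(C)C | starting material
10 | 1,4-bis(trimethylsilyl)buta-1,3-diyne | C[Si](C)(C)C#CC#C[Si](C)(C)C | intermediate
11 | lithium 4-(trimethylsilyl)buta-1,3-diyn-1-ide | [Li]C#CC#C[Si](C)(C)C | intermediate
12 | buta-1,3-diyn-1-yl(trimethyl)silane | C#CC#C[Si](C)(C)C | intermediate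
13 | dimethyl[(1E)-2-methyl-4-(trimethylsilyl)but-1-en-3-yn-1-yl]alumane | C[Al](C)/C=C(C)/C#C[Si](C)(C)C | intermediate
14 | [(3E)-4-iodo-3-methylbut-3-en-1-yn-1-yl](trimethyl)silane | I/C=C(C)/C#C[Si](C)(C)C | intermediate
15 | (1E)-4-bromo-1-iodo-2-methylbut-1-en-3-yne | I/C=C(C)/C#CBr | intermediate
16 | (1E,3Z)-4-bromo-3-chloro-1-iodo-2-methylbuta-1,3-diene | I/C=C(C)/C(Cl)=C/Br | intermediate
17 | [(1E,3Z)-4-bromo-3-chloro-2-methylbuta-1,3-dien-1-yl]magnesium chloride | Cl[Mg]/C=C(C)/C(Cl)=C/Br | intermediate
18 | chloromagnesium (2R,3R,5E,7Z)-2,8-dibromo-1,7-dichloro-2,6-dimethylocta-5,7-dien-3-yl sulfate | C[C@](Br)(CCl)[C@H](OS(=O)(=O)[O-])C/C=C(C)/C(Cl)=C/Br.[Mg+]Cl | intermediate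
19 | (2R,3R,5E,7Z)-2,8-dibromo-1,7-dichloro-2,6-dimethylocta-5,7-dien-3-ol | C[C@](Br)(CCl)[C@H](O)C/C=C(C)/C(Cl)=C/Br | intermediate
20 | (2R,3R)-3-bromo-1-[(2S,3R)-3-[(Z)-2-bromo-1-chloroethenyl]-3-methyloxiran-2-yl]-4-chloro-3-methylbutan-2-ol (CNP0151438.1) | C[C@](Br)(CCl)[C@H](O)C[C@@H]1O[C@@]1(C)/C(Cl)=C/Br | target

**Step count**
Total: 13 steps. Longest linear sequence: 8 steps (steps 1–6, 12, 13, from prenyl acetate). The other branch runs 7 steps (steps 7–11, 12, 13).

**Steps most likely to fail, with fallbacks**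

Step 11, anti-hydrochlorination of 15. The regio- and stereochemistry of HCl addition, and the survival of the alkenyl iodide beside a palladium salt, are not secured for this dienyl system. The fallback sets out from 14 and comes back to the route at 16, replacing steps 10 and 11 with a haloboration logic. K2CO3 in MeOH removes the silyl group to give (1E)-1-iodo-2-methylbut-1-en-3-yne F1. BCl3 in CH2Cl2 (−78 to 0 °C) adds B–Cl syn and Markovnikov across the terminal alkyne to give dichloro[(1Z,3E)-2-chloro-4-iodo-3-methylbuta-1,3-dien-1-yl]borane F2, which aqueous work-up converts to [(1Z,3E)-2-chloro-4-iodo-3-methylbuta-1,3-dien-1-yl]boronic acid F3. NBS in MeCN then replaces boron by bromine with retention, so Cl and Br end up cis, giving 16.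

Step 12, fragment union. The I/Mg exchange has to outrun attack at the vinylic C–Br and deprotonation of the CHBr= hydrogen. The organocopper species could also attack the tertiary bromide, which sits β to the sulfate oxygen, and cause reductive elimination. The fallback sets out from 6 and comes back at 19, joining the halves by olefin metathesis with no organomagnesium or organocopper species. NaIO4 cleaves 6 to (2R)-2-bromo-3-chloro-2-methylpropanal F4, which has no α-hydrogen and is configurationally stable. Brown allylation with (+)-B-allyldiisopinocampheylborane (from (−)-α-pinene; Et2O, −78 °C, non-oxidative work-up) gives (2R,3R)-2-bromo-1-chloro-2-methylhex-5-en-3-ol F5. In parallel, commercial 2-methylbut-1-en-3-yne is brominated (NBS, cat. AgNO3) to 4-bromo-2-methylbut-1-en-3-yne F6 and hydrochlorinated as in step 11 to (3Z)-4-bromo-3-chloro-2-methylbuta-1,3-diene F7. Cross-metathesis of F5 with excess F7 (Hoveyda–Grubbs II, CH2Cl2, 40 °C) forms the trisubstituted 5E alkene and gives 19 after removal of the minor 5Z isomer.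

Step 13, directed epoxidation. The diene is deactivated by the halovinyl group, so the reaction may be slow; vanadium may instead oxidise the secondary alcohol, or the 1,3-syn selectivity may be modest. The fallback sets out from 19 and comes back at 20, replacing substrate control by reagent control. TESOTf with 2,6-lutidine gives triethyl{[(2R,3R,5E,7Z)-2,8-dibromo-1,7-dichloro-2,6-dimethylocta-5,7-dien-3-yl]oxy}silane F8. Shi epoxidation with the L-fructose-derived (ent-Shi) ketone, Oxone, K2CO3-buffered MeCN/DMM/H2O, 0 °C, gives triethyl{[(2R,3R)-3-bromo-1-[(2S,3R)-3-[(Z)-2-bromo-1-chloroethenyl]-3-methyloxiran-2-yl]-4-chloro-3-methylbutan-2-yl]oxy}silane F9. HF·pyridine buffered with pyridine in THF at 0 °C removes the silyl group without opening the oxirane, giving 20.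

**Further compounds**
F1 | step 11 | (1E)-1-iodo-2-methylbut-1-en-3-yne | I/C=C(C)/C#C
F2 | step 11 | dichloro[(1Z,3E)-2-chloro-4-iodo-3-methylbuta-1,3-dien-1-yl]borane | ClB(Cl)/C=C(Cl)/C(C)=C/I
F3 | step 11 | [(1Z,3E)-2-chloro-4-iodo-3-methylbuta-1,3-dien-1-yl]boronic acid | OB(O)/C=C(Cl)/C(C)=C/I
F4 | step 12 | (2R)-2-bromo-3-chloro-2-methylpropanal | C[C@](Br)(CCl)C=O
F5 | step 12 | (2R,3R)-2-bromo-1-chloro-2-methylhex-5-en-3-ol | C[C@](Br)(CCl)[C@H](O)CC=C
F6 | step 12 | 4-bromo-2-methylbut-1-en-3-yne | C=C(C)C#CBr
F7 | step 12 | (3Z)-4-bromo-3-chloro-2-methylbuta-1,3-diene | C=C(C)/C(Cl)=C/Br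
F8 | step 13 | triethyl{[(2R,3R,5E,7Z)-2,8-dibromo-1,7-dichloro-2,6-dimethylocta-5,7-dien-3-yl]oxy}silane | C[C@](Br)(CCl)[C@H](O[Si](CC)(CC)CC)C/C=C(C)/C(Cl)=C/Br
F9 | step 13 | triethyl{[(2R,3R)-3-bromo-1-[(2S,3R)-3-[(Z)-2-bromo-1-chloroethenyl]-3-methyloxiran-2-yl]-4-chloro-3-methylbutan-2-yl]oxy}silane | C[C@](Br)(CCl)[C@H](O[Si](CC)(CC)CC)C[C@@H]1O[C@@]1(C)/C(Cl)=C/Br
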